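The isoflavone is cut through ring C at three bonds, C4–C4a, C8a–O1 and O1–C2. This leaves a 3,5-dimethoxybenzyne for ring A and a 2-aryl-3-methoxyacrylic acid carrying C2, C3, C4, O1 and ring B. The feature exploited is the ortho pair C4a (acyl) and C8a (O1) of ring A with the C5 oxygen next to C4a, which is the orientation in which a 3-alkoxyaryne accepts a carboxylate. One fluoride-triggered operation inserts the aryne into the acid C–O bond and closes the pyranone by loss of methanol. The precursors are an ortho-silylaryl triflate and the free acid. The C6 prenyl group follows by 5-O-demethylation, O-allylation, Claisen shift and cross metathesis.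

Key step: step 6

Remark: the target has no stereocentre and no stereogenic double bond. The E geometry of the methoxyacrylate intermediates is the one expected from enolate O-methylation and is erased when ring C closes, so an E/Z mixture would serve equally.

Step 1
Reactants: 1 3,5-dimethoxyphenol
Product: 2 2-bromo-3,5-dimethoxyphenol
Conditions: NBS (1.0 equiv), CH2Cl2, −78 °C to rt
Reagents that add atoms: N-bromosuccinimide, O=C1CCC(=O)N1Br
Why: Electrophilic aromatic bromination of a phloroglucinol-type ring, in which the two equivalent positions ortho to the hydroxyl (C2, C6) outnumber and are less crowded than C4 between the two methoxy groups, and one equivalent of NBS at low temperature should hold the reaction at the monobromide, any minor isomer being removable by chromatography.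

Step 2
Reactants: 2 2-bromo-3,5-dimethoxyphenol
Product: 5 3,5-dimethoxy-2-(trimethylsilyl)phenyl trifluoromethanesulfonate, via aryl trimethylsilyl ether 3 (not isolated), via lithium 2-silylphenolate 4 (not isolated)
Conditions: HMDS, THF, reflux, then evaporate; n-BuLi, THF, −100 °C to −80 °C; Tf2O, −100 °C to rt
Reagents that add atoms: hexamethyldisilazane, C[Si](C)(C)N[Si](C)(C)C; trifluoromethanesulfonic anhydride, O=S(=O)(OS(=O)(=O)C(F)(F)F)C(F)(F)F
Why: Standard one-pot conversion of an ortho-bromophenol into an ortho-silylaryl triflate by O-silylation, bromine–lithium exchange, retro-Brook 1,3 shift of silicon from oxygen to the aryl carbanion and triflation of the released phenolate, the exchange at −100 °C being much faster than any methoxy-directed lithiation.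

Step 3
Reactants: 6 2,4,5-trimethoxyphenylacetic acid
Product: 7 methyl 2-(2,4,5-trimethoxyphenyl)acetate
Conditions: MeOH, H2SO4 (cat.), reflux
Reagents that add atoms: methanol, CO
Why: Fischer esterification removes the acidic proton so that the benzylic CH2 can be deprotonated cleanly in the next step.

Step 4
Reactants: 7 methyl 2-(2,4,5-trimethoxyphenyl)acetate; 8 methyl formate
Product: 10 methyl (E)-3-methoxy-2-(2,4,5-trimethoxyphenyl)acrylate, via sodium formyl enolate 9 (not isolated)
Conditions: NaH, HCO2Me (excess), THF, 0 °C to rt; then Me2SO4, DMF, rt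
Reagents that add atoms: dimethyl sulfate, COS(=O)(=O)OC
Why: Crossed Claisen condensation with the non-enolisable formate is driven by formation of the stabilised enolate 9, and the hard electrophile Me2SO4 in a dipolar medium alkylates that enolate on oxygen, the sequence used for beta-methoxyacrylate fungicides, where the E isomer predominates.

Step 5
Reactants: 10 methyl (E)-3-methoxy-2-(2,4,5-trimethoxyphenyl)acrylate
Product: 11 (E)-3-methoxy-2-(2,4,5-trimethoxyphenyl)acrylic acid
Conditions: LiOH, THF/MeOH/H2O, 50 °C; then 1 M HCl to pH 3, 0 °C
Reagents that add atoms: lithium hydroxide, [Li+].[OH-]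
Why: Saponification by acyl–oxygen cleavage, in which conjugate attack of methoxide from the co-solvent at the beta-carbon is degenerate and cold, mild acidification spares the push–pull enol ether.

Step 6
Reactants: 5 3,5-dimethoxy-2-(trimethylsilyl)phenyl trifluoromethanesulfonate; 11 (E)-3-methoxy-2-(2,4,5-trimethoxyphenyl)acrylic acid
Product: 14 5,7-dimethoxy-3-(2,4,5-trimethoxyphenyl)chromen-4-one, via 3,5-dimethoxybenzyne 12 (not isolated), via cesium 2-acylphenolate 13 (not isolated)
Conditions: 5 (1.5 equiv), CsF (4 equiv), THF (0.02 M), argon, sealed tube, 125 °C; aq NH4Cl work-up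
Reagents that add atoms: none
Why: Proposed new method: fluoride removes the silyl group of 5 and triflate leaves to give aryne 12, while CsF turns 11 into its carboxylate, whose oxygen adds to the aryne carbon meta to the flanking methoxy group (future C8a) and leaves the aryl anion on the carbon ortho to that group (future C4a). This anion attacks the adjacent ester carbonyl through a four-membered alkoxide that collapses with C–O cleavage, an anionic Fries-type 1,3 shift of the acyl group from oxygen to carbon that forms C4–C4a and phenolate 13. The phenolate oxygen then adds to C2 of the beta-methoxy enone in a 6-endo-trig oxa-Michael step and the enolate expels methoxide, so ring C closes by addition–elimination directly at the pyranone oxidation level. The closest known reaction type is the CsF-mediated insertion of arynes into the C–O bond of carboxylic acids, which gives ortho-hydroxyaryl ketones, chroman-4-ones from alkenoic acids and flavones from arylpropiolic acids, whereas a beta-alkoxyacrylic acid has not been tried as partner. No stereocentre is formed, and the regioselectivity needed rests on the inductive and distortion bias of the methoxy group next to the triple bond, since the remote methoxy group lies meta and para to the aryne carbons and exerts only a weak influence that cannot override it. The chemoselectivity needed, acyl shift faster than protonation of the aryl anion or its conjugate attack on the acrylate, is served by the proximity of the carbonyl carbon in the preferred ester conformer, by high dilution in an aprotic solvent at high temperature, and by excess CsF buffering the single acidic proton, which finally neutralises the methoxide released.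

Step 7
Reactants: 14 5,7-dimethoxy-3-(2,4,5-trimethoxyphenyl)chromen-4-one
Product: 15 5-hydroxy-7-methoxy-3-(2,4,5-trimethoxyphenyl)chromen-4-one
Conditions: BCl3 (1.5 equiv), CH2Cl2, −78 °C to 0 °C; then H2O
Reagents that add atoms: none
Why: Chelation-controlled Lewis-acid ether cleavage, in which BCl3 binds the C4 carbonyl and the peri 5-methoxy oxygen in a six-membered chelate so that chloride removes only that methyl group, while the 7-, 2'-, 4'- and 5'-methoxy groups cannot form such a chelate and should survive at low temperature.

Step 8
Reactants: 15 5-hydroxy-7-methoxy-3-(2,4,5-trimethoxyphenyl)chromen-4-one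
Product: 16 5-(allyloxy)-7-methoxy-3-(2,4,5-trimethoxyphenyl)chromen-4-one
Conditions: allyl bromide, K2CO3, DMF, 60 °C
Reagents that add atoms: allyl bromide, C=CCBr
Why: Williamson etherification at the only acidic site, for which an unhindered primary allylic bromide in warm DMF is chosen because the hydrogen-bonded, peri-hindered 5-OH is known to accept such halides but reacts poorly with tertiary allylic or propargylic electrophiles.

Step 9
Reactants: 16 5-(allyloxy)-7-methoxy-3-(2,4,5-trimethoxyphenyl)chromen-4-one
Product: 17 6-allyl-5-hydroxy-7-methoxy-3-(2,4,5-trimethoxyphenyl)chromen-4-one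
Conditions: N,N-diethylaniline, argon, 200 °C
Reagents that add atoms: none
Why: Aromatic Claisen [3,3] rearrangement, in which one ortho position of O5 is the ring-fusion carbon C4a, so the allyl group can settle only at C6, and the dienone tautomerises to a phenol that is locked by its hydrogen bond to the C4 carbonyl.

Step 10
Reactants: 17 6-allyl-5-hydroxy-7-methoxy-3-(2,4,5-trimethoxyphenyl)chromen-4-one
Product: 18 5-hydroxy-7-methoxy-6-(3-methylbut-2-enyl)-3-(2,4,5-trimethoxyphenyl)chromen-4-one (target)
Conditions: second-generation Grubbs catalyst (H2IMes)(PCy3)Cl2Ru=CHPh (5 mol %), 2-methyl-2-butene (large excess), CH2Cl2, 40 °C, sealed tube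
Reagents that add atoms: 2-methyl-2-butene, CC=C(C)C
Why: Olefin cross metathesis of a terminal allylarene with excess 2-methyl-2-butene is the established way to turn allyl into prenyl, tolerates free chelated phenols, raises no E/Z question at the dimethyl terminus, and leaves the hindered, electron-poor C2=C3 bond of the pyranone untouched.

Compound list
1 | 3,5-dimethoxyphenol | COc1cc(O)cc(OC)c1 | starting material
2 | 2-bromo-3,5-dimethoxyphenol | COc1cc(O)c(Br)c(OC)c1 | intermediate
3 | (2-bromo-3,5-dimethoxyphenoxy)trimethylsilane | COc1cc(O[Si](C)(C)C)c(Br)c(OC)c1 | intermediate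
4 | lithium 3,5-dimethoxy-2-(trimethylsilyl)phenolate | [Li+].COc1cc([O-])c([Si](C)(C)C)c(OC)c1 | intermediate
5 | 3,5-dimethoxy-2-(trimethylsilyl)phenyl trifluoromethanesulfonate | COc1cc(OC)c([Si](C)(C)C)c(OS(=O)(=O)C(F)(F)F)c1 | intermediate
6 | 2,4,5-trimethoxyphenylacetic acid | COc1cc(OC)c(CC(=O)O)cc1OC | starting material
7 | methyl 2-(2,4,5-trimethoxyphenyl)acetate | COC(=O)Cc1cc(OC)c(OC)cc1OC | intermediate
8 | methyl formate | COC=O | starting material
9 | sodium (E)-3-methoxy-3-oxo-2-(2,4,5-trimethoxyphenyl)prop-1-en-1-olate | [Na+].[O-]/C=C(/C(=O)OC)c1cc(OC)c(OC)cc1OC | intermediate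
10 | methyl (E)-3-methoxy-2-(2,4,5-trimethoxyphenyl)acrylate | CO/C=C(/C(=O)OC)c1cc(OC)c(OC)cc1OC | intermediate
11 | (E)-3-methoxy-2-(2,4,5-trimethoxyphenyl)acrylic acid | CO/C=C(/C(=O)O)c1cc(OC)c(OC)cc1OC | intermediate
12 | 3,5-dimethoxybenzyne | COC1=CC(OC)=CC#C1 | intermediate
13 | cesium 3,5-dimethoxy-2-[(E)-3-methoxy-2-(2,4,5-trimethoxyphenyl)acryloyl]phenolate | [Cs+].[O-]c1cc(OC)cc(OC)c1C(=O)/C(=C/OC)c1cc(OC)c(OC)cc1OC | intermediate
14 | 5,7-dimethoxy-3-(2,4,5-trimethoxyphenyl)chromen-4-one | COc1cc(OC)c2c(c1)occ(-c1cc(OC)c(OC)cc1OC)c2=O | intermediate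
15 | 5-hydroxy-7-methoxy-3-(2,4,5-trimethoxyphenyl)chromen-4-one | COc1cc(O)c2c(c1)occ(-c1cc(OC)c(OC)cc1OC)c2=O | intermediate
16 | 5-(allyloxy)-7-methoxy-3-(2,4,5-trimethoxyphenyl)chromen-4-one | C=CCOc1cc(OC)cc2occ(-c3cc(OC)c(OC)cc3OC)c(=O)c12 | intermediate
17 | 6-allyl-5-hydroxy-7-methoxy-3-(2,4,5-trimethoxyphenyl)chromen-4-one | C=CCc1c(OC)cc2occ(-c3cc(OC)c(OC)cc3OC)c(=O)c2c1O | intermediate
18 | 5-hydroxy-7-methoxy-6-(3-methylbut-2-enyl)-3-(2,4,5-trimethoxyphenyl)chromen-4-one | COc1cc(OC)c(-c2coc3cc(OC)c(CC=C(C)C)c(O)c3c2=O)cc1OC | target

Total step count: 10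
Longest linear sequence: 8 steps (steps 3, 4, 5, 6, 7, 8, 9 and 10, from 6). The aryne branch (steps 1 and 2) is shorter by one step.

Steps most likely to fail

1. Step 6. The aryl anion may be protonated, or may attack the acrylate beta-carbon, before the acyl shift takes place. The acid may also lose CO2 at 125 °C, and liberated methoxide may consume aryne. The fallback is the known deoxybenzoin route, which sets out from 1 and 6 and comes back at 14. Friedel–Crafts acylation of 1 with 6 in neat BF3·OEt2 at 85 °C, held ortho to the hydroxyl by boron chelation, should give 1-(2-hydroxy-4,6-dimethoxyphenyl)-2-(2,4,5-trimethoxyphenyl)ethanone F1. Heating this ketone with N,N-dimethylformamide dimethyl acetal in toluene should supply C2 as (E)-3-(dimethylamino)-1-(2-hydroxy-4,6-dimethoxyphenyl)-2-(2,4,5-trimethoxyphenyl)prop-2-en-1-one F2. This enaminone closes in the same flask by attack of the phenol on the enamine carbon and loss of the amine, giving 14.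

2. Step 1. Bromination may occur para to the hydroxyl or run on to twofold substitution, and the isomers may be hard to separate. The fallback replaces electrophilic substitution by directed ortho-metalation. It sets out from 1, bypasses 2 and comes back at 5.
   - Carbamoylation (Et2NCOCl, NaH, THF) should give 3,5-dimethoxyphenyl diethylcarbamate F3.
   - Lithiation with s-BuLi and TMEDA in THF at −78 °C should occur at C2, where the carbamate and a methoxy group cooperate. A TMSCl quench should then give 3,5-dimethoxy-2-(trimethylsilyl)phenyl diethylcarbamate F4.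
   - Reductive removal of the carbamate with LiAlH4 in THF should give 3,5-dimethoxy-2-(trimethylsilyl)phenol F5.
   - Triflation of F5 (Tf2O, pyridine, CH2Cl2, 0 °C) gives 5.

3. Step 9. At 200 °C a following Cope shift may carry the allyl group on to the para position C8. The new phenol may also cyclise onto the allyl double bond, or the material may degrade. The fallback forms the C6–C bond by cross-coupling instead of by a sigmatropic shift. It sets out from 15, bypasses 16 and comes back at 17. Iodination with BnNMe3ICl2 and CaCO3 in CH2Cl2/MeOH at rt attacks free phenols far more readily than aryl ethers and is directed ortho to the 5-OH, so it should give 5-hydroxy-6-iodo-7-methoxy-3-(2,4,5-trimethoxyphenyl)chromen-4-one F6. Stille coupling of F6 with allyltributylstannane (Pd(PPh3)4, DMF, 90 °C) should give 17.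

Further compounds
F1 | step 6 | 1-(2-hydroxy-4,6-dimethoxyphenyl)-2-(2,4,5-trimethoxyphenyl)ethanone | COc1cc(O)c(C(=O)Cc2cc(OC)c(OC)cc2OC)c(OC)c1
F2 | step 6 | (E)-3-(dimethylamino)-1-(2-hydroxy-4,6-dimethoxyphenyl)-2-(2,4,5-trimethoxyphenyl)prop-2-en-1-one | CN(C)/C=C(/C(=O)c1c(O)cc(OC)cc1OC)c1cc(OC)c(OC)cc1OC
F3 | step 1 | 3,5-dimethoxyphenyl diethylcarbamate | CCN(CC)C(=O)Oc1cc(OC)cc(OC)c1
F4 | step 1 | 3,5-dimethoxy-2-(trimethylsilyl)phenyl diethylcarbamate | CCN(CC)C(=O)Oc1cc(OC)cc(OC)c1[Si](C)(C)C
F5 | step 1 | 3,5-dimethoxy-2-(trimethylsilyl)phenol | COc1cc(O)c([Si](C)(C)C)c(OC)c1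
F6 | step 9 | 5-hydroxy-6-iodo-7-methoxy-3-(2,4,5-trimethoxyphenyl)chromen-4-one | COc1cc2occ(-c3cc(OC)c(OC)cc3OC)c(=O)c2c(O)c1I
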